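At the last reading of each run below, compare the side product gained with the electrophile lost; that ratio tells you where a lost electrophile ends up. In these flasks electrophile meets free base and protonated nucleophile, the target appears, and a side product takes up two electrophiles.

| flask | electrophile | free base | protonated nucleophile | remark | time |
|---|---|---|---|---|---|
| Tuesday's | 0.13 mM | 0.16 mM | 0.50 mM | run made earlier |  |
| Friday's | 0.30 mM | 0.16 mM | 0.50 mM | run made earlier |  |
| Sunday's | 0.20 mM | 0.24 mM | 0.50 mM | run made earlier |  |
| eta | 0.20 mM | 0.160 mM | 0.500 mM |  | 20 min |
| alpha | 0.20 mM | 0.160 mM | 0.500 mM |  | 5.0 min |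
| zeta | 0.20 mM | 0.160 mM | 0.500 mM |  | 10 min |

| run | time / min | side product / % | target / % | electrophile / % |
|---|---|---|---|---|
| Tuesday's | 0.500 | 3 | 1 | 95 |
| Tuesday's | 1.33 | 1 | 3 | 95 |
| Tuesday's | 2.50 | 10 | 3 | 87 |
| Tuesday's | 4.00 | 17 | 3 | 81 |
| Friday's | 0.500 | 2 | 2 | 100 |
| Friday's | 1.33 | 3 | 3 | 96 |
| Friday's | 2.50 | 9 | 4 | 89 |
| Friday's | 4.00 | 14 | 0 | 87 |
| Sunday's | 1.00 | 1 | 1 | 95 |
| Sunday's | 2.00 | 7 | 0 | 89 |
| Sunday's | 3.00 | 13 | 0 | 85 |
| Sunday's | 4.00 | 17 | 3 | 79 |

(scatter of a reading: 1.5 percentage points)

- percentages count the electrophile that a species holds: one side product counts as two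
- the numbers in the tables scatter with a standard deviation of 1.5 percentage points

- which of these there is most of at the end, counted by the electrophile in it, eta (target / electrophile / side product)
- which of these there is most of at the end, counted by the electrophile in it, alpha (target / electrophile / side product)
- which of these there is most of at the end, counted by the electrophile in it, zeta (target / electrophile / side product)
- amount of the one of these that there is most of at the end, in percent of the electrophile charged, eta
- amount of the one of these that there is most of at the end, in percent of the electrophile charged, alpha
- amount of the one of these that there is most of at the end, in percent of the electrophile charged, zeta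

The ratio reads 0.895 on Tuesday, 1.08 on Friday and 0.810 on Sunday, so a lost electrophile mostly lands in side product, and Tuesday's target reads just 3%. Side product should therefore lead once the electrophile has dropped past about 0.5 of its charge.

Tuesday's and Friday's charges bracket our 0.20 mM, so I average their decay: 0.0437 min⁻¹, a halving time of 15.8 min. That is shorter than eta's 20 min.

Sunday, with more free base, reads faster at 0.0589 min⁻¹; that rests on one scattered reading, so I take it as a hint that the base takes part. I assume one free base is paid per electrophile lost. This gives the base cover, the charged free base over the charged electrophile: 80.0%. On that assumption free base is the limiting reagent.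

The weak link is that each decay rests on one reading. So I count each run's loss twice, from the electrophile and from side product plus target, and average. This gives 0.0452 min⁻¹. I commit to electrophile at 79.8% in alpha and 63.6% in zeta. In eta it is 40.5%, which leaves side product first at about 56.5%. Eta's reckoned loss of 59.5% stays inside its cover.

The forecast put electrophile first in eta at 52%, saying “electrophile still leads, narrowly”, with 79% in alpha and 66% in zeta.

The flasks give side product first in eta at 57.0%, electrophile in alpha at 79.0%, and electrophile in zeta at 62.7%.

    electrophile + nucleophile ⇌ acid set free + target (K = 0.530, k = 230 M⁻¹ s⁻¹)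
    nucleophile + acid set free ⇌ protonated nucleophile, settled at all times (K = 6.50 × 10⁷ M⁻¹)
    acid set free + free base ⇌ salt of the base (K = 7.30 × 10⁷ M⁻¹, k = 280 M⁻¹ s⁻¹)
    electrophile + target → side product (k = 110 M⁻¹ s⁻¹)

Eta lost 0.117 mM of electrophile, which is 58.4% of its charge and inside its cover of 80.0%, and it holds 0.117 mM of salt of the base. Now take the neighbour, eta with 0.064 mM of free base. Its cover is 32.0%, so you reckon electrophile first at about 68.0%. That neighbour gives electrophile first at 64.6% and side product at 35.0%, with 6.37% of its free base left, and beside 0.0599 mM of salt of the base stands 0.0124 mM of acid set free.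

Readings and results are simulated with made-up constants.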